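**Plan**

- Locants follow germacranolide numbering: ring C1–C10; lactone C6–O–C12(=O)–C11(=C13)–C7; C14 on C10; C15 on C4. Retrosynthesis: after desilylation, the C3 ketone and C1 carbinol are returned to a 3,5-bridged isoxazoline. Cutting its C2–C3 and O–C1 bonds together (nitrile oxide plus vinyl group) opens the ten-membered ring to a monocyclic trans-lactone.
- Enabling feature: in ring C1–C10 the C3 ketone and the C1 carbinol are 1,3-related across C2. C3 is conjugated to the ring (Z)-C4=C5 alkene, so it can be carried as an enal oxime. C1 sits on quaternary C10, so it can be a vinyl carbinol. The (Z)-alkene and the trans-lactone ring fold the chain.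
- Earlier cuts: C11=C13 (Horner–Wadsworth–Emmons with formaldehyde), C7–C11 (O6-tethered phosphonoacetate opening a C7–C8 epoxide), C6–C7 (acetylide plus Weinreb amide), C8–C9 (acetylide plus epoxide), C1=C2 (Wittig).
- Forward order: a C3–C6 fragment and a C7–C10/C1–C2 fragment are joined at C6–C7. The γ-lactone ring is closed first. The isoxazoline ring and the ten-membered carbocycle then close in one operation, which is the last ring closure of the skeleton. Methylenation, N–O cleavage and desilylation finish the route.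
- Stereochemistry: C10 from a chiral-pool epoxy alcohol; C6 by Corey–Bakshi–Shibata reduction; C7 and C8 by matched Sharpless epoxidation followed by SN2 inversion at C7; C1 in the cycloaddition under control of C10; (Z)-C4=C5 from a butenolide ring.

Key step: step 16

Assumption: the target is taken as the open 3-keto-1,10-diol exactly as drawn; any ring–chain equilibrium with a C3–O–C10 hemiketal is a property of the compound and needs no separate step.

**Route**

Step 1
Reactants: 1 4-methylfuran-2(5H)-one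
Product: 2 (Z)-4-hydroxy-N-methoxy-N,3-dimethylbut-2-enamide
Conditions: MeNH(OMe)·HCl, AlMe3, CH2Cl2, 0 °C → rt
Reagents that add atoms: N,O-dimethylhydroxylamine hydrochloride, CNOC.Cl
Why: Weinreb aminolysis of the lactone by the aluminium amide cleaves the acyl C–O bond, so the ring-enforced cis relation of C3 and C6 is carried into the (Z)-alkene.

Step 2
Reactants: 2 (Z)-4-hydroxy-N-methoxy-N,3-dimethylbut-2-enamide
Product: 3 (Z)-N-methoxy-N,3-dimethyl-4-(triethylsilyloxy)but-2-enamide
Conditions: Et3SiCl, imidazole, CH2Cl2, 0 °C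
Reagents that add atoms: chlorotriethylsilane, CC[Si](Cl)(CC)CC
Why: Standard silylation of the primary allylic alcohol, done at once so that the hydroxy amide cannot relactonise.

Step 3
Reactants: 4 (S)-2-methylglycidol
Product: 5 (R)-2-methylpent-4-yne-1,2-diol
Conditions: LiC≡CH·H2NCH2CH2NH2, DMSO, 0 °C → rt; then H2O
Reagents that add atoms: lithium acetylide ethylenediamine complex, [Li]C#C.NCCN
Why: SN2 opening of the 2,2-disubstituted epoxide at its CH2 terminus by acetylide leaves the quaternary stereocentre (future C10) untouched.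

Step 4
Reactants: 5 (R)-2-methylpent-4-yne-1,2-diol
Product: 6 (R)-2-methyl-1,2-bis(triethylsilyloxy)pent-4-yne
Conditions: Et3SiOTf, 2,6-lutidine, CH2Cl2, −78 → 0 °C
Reagents that add atoms: triethylsilyl trifluoromethanesulfonate, CC[Si](CC)(CC)OS(=O)(=O)C(F)(F)F
Why: Silyl triflate silylation caps both the primary and the hindered tertiary hydroxyl.

Step 5
Reactants: 6 (R)-2-methyl-1,2-bis(triethylsilyloxy)pent-4-yne
Product: 7 (R)-2-methyl-2-(triethylsilyloxy)pent-4-ynal
Conditions: (COCl)2, DMSO, CH2Cl2, −78 → −30 °C; then Et3N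
Reagents that add atoms: none
Why: Swern conditions oxidise a primary triethylsilyl ether directly to the aldehyde, while the tertiary silyl ether, which has no carbinol hydrogen, survives.

Step 6
Reactants: 7 (R)-2-methyl-2-(triethylsilyloxy)pent-4-ynal
Product: 8 (R)-3-methyl-3-(triethylsilyloxy)hex-1-en-5-yne
Conditions: Ph3PCH3Br, KN(SiMe3)2, THF, 0 °C
Reagents that add atoms: methyltriphenylphosphonium bromide, C[P+](c1ccccc1)(c1ccccc1)c1ccccc1.[Br-]
Why: Wittig methylenation of the non-enolisable α-quaternary aldehyde gives the C1=C2 vinyl group without risk to C10.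

Step 7
Reactants: 8 (R)-3-methyl-3-(triethylsilyloxy)hex-1-en-5-yne; 3 (Z)-N-methoxy-N,3-dimethyl-4-(triethylsilyloxy)but-2-enamide
Product: 10 (2Z,8R)-2,8-dimethyl-1,8-bis(triethylsilyloxy)deca-2,9-dien-5-yn-4-one, via lithium acetylide of the alkyne 9 (not isolated)
Conditions: n-BuLi, THF, −78 °C; then 3, −78 → 0 °C; then H2O
Reagents that add atoms: none
Why: Acylation of a lithium acetylide by a Weinreb amide stops at the ketone through the chelated tetrahedral intermediate and joins the fragments at C6–C7.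

Step 8
Reactants: 10 (2Z,8R)-2,8-dimethyl-1,8-bis(triethylsilyloxy)deca-2,9-dien-5-yn-4-one
Product: 11 (2Z,4R,8R)-2,8-dimethyl-1,8-bis(triethylsilyloxy)deca-2,9-dien-5-yn-4-ol
Conditions: (R)-2-methyl-CBS-oxazaborolidine (20 mol %), catecholborane, toluene, −78 °C
Reagents that add atoms: none
Why: Corey–Bakshi–Shibata reduction, in which the Z-trisubstituted alkenyl group acts as the large and the slim alkynyl group as the small substituent, so the (R)-catalyst should give the (R)-carbinol at C6; catecholborane leaves the alkenes alone.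

Step 9
Reactants: 11 (2Z,4R,8R)-2,8-dimethyl-1,8-bis(triethylsilyloxy)deca-2,9-dien-5-yn-4-ol
Product: 12 (2Z,4S,5E,8R)-2,8-dimethyl-1,8-bis(triethylsilyloxy)deca-2,5,9-trien-4-ol
Conditions: NaAlH2(OCH2CH2OMe)2, THF, 0 °C → rt; then aq. potassium sodium tartrate
Reagents that add atoms: none
Why: Hydroxyl-directed trans-hydroalumination of the propargylic alcohol and protonolysis should give only the (E)-C7=C8 alkene (the C6 descriptor changes by priority only).

Step 10
Reactants: 12 (2Z,4S,5E,8R)-2,8-dimethyl-1,8-bis(triethylsilyloxy)deca-2,5,9-trien-4-ol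
Product: 13 (1R,2Z)-3-methyl-1-{(2R,3R)-3-[(2R)-2-methyl-2-(triethylsilyloxy)but-3-en-1-yl]oxiran-2-yl}-4-(triethylsilyloxy)but-2-en-1-ol
Conditions: Ti(OiPr)4 (cat.), D-(−)-diisopropyl tartrate (cat.), t-BuOOH, 4 Å MS, CH2Cl2, −20 °C
Reagents that add atoms: tert-butyl hydroperoxide, CC(C)(C)OO
Why: Sharpless asymmetric epoxidation, in which the C6 configuration is matched with D-(−)-tartrate for the C7=C8 alkene and should give the anti (erythro) epoxy alcohol, setting C7 and C8; the C4=C5 side is the mismatched, cis-substituted partner and the silylated vinyl carbinol is no substrate.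

Step 11
Reactants: 13 (1R,2Z)-3-methyl-1-{(2R,3R)-3-[(2R)-2-methyl-2-(triethylsilyloxy)but-3-en-1-yl]oxiran-2-yl}-4-(triethylsilyloxy)but-2-en-1-ol
Product: 14 (1R,2Z)-3-methyl-1-{(2S,3R)-3-[(2R)-2-methyl-2-(triethylsilyloxy)but-3-en-1-yl]oxiran-2-yl}-4-(triethylsilyloxy)but-2-en-1-yl 2-(diethoxyphosphoryl)acetate
Conditions: (EtO)2P(O)CH2CO2H, DCC, DMAP (cat.), CH2Cl2, 0 °C → rt
Reagents that add atoms: diethylphosphonoacetic acid, CCOP(=O)(CC(=O)O)OCC
Why: Steglich esterification tethers the two-carbon nucleophile (C11, C12) to O6 without touching the epoxide (the oxirane descriptor changes by priority only).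

Step 12
Reactants: 14 (1R,2Z)-3-methyl-1-{(2S,3R)-3-[(2R)-2-methyl-2-(triethylsilyloxy)but-3-en-1-yl]oxiran-2-yl}-4-(triethylsilyloxy)but-2-en-1-yl 2-(diethoxyphosphoryl)acetate
Product: 15 diethyl {(4R,5R)-4-[(1R,3R)-1-hydroxy-3-methyl-3-(triethylsilyloxy)pent-4-en-1-yl]-5-[(Z)-2-methyl-3-(triethylsilyloxy)prop-1-en-1-yl]-2-oxooxolan-3-yl}phosphonate (C11 epimers)
Conditions: NaH, THF, 0 °C → rt; then AcOH
Reagents that add atoms: none
Why: 5-exo-tet opening of the epoxide by the O6-tethered phosphonoacetate anion (a carbon analogue of the Stork epoxynitrile cyclisation) should form C7–C11 with SN2 inversion at C7, giving the trans-lactone and leaving the C8 oxygen with retention; the alkoxide is quenched at once by the acidic α-phosphono C–H.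

Step 13
Reactants: 15 diethyl {(4R,5R)-4-[(1R,3R)-1-hydroxy-3-methyl-3-(triethylsilyloxy)pent-4-en-1-yl]-5-[(Z)-2-methyl-3-(triethylsilyloxy)prop-1-en-1-yl]-2-oxooxolan-3-yl}phosphonate
Product: 16 diethyl {(4R,5R)-4-[(1R,3R)-3-methyl-1-(2-methylpropanoyloxy)-3-(triethylsilyloxy)pent-4-en-1-yl]-5-[(Z)-2-methyl-3-(triethylsilyloxy)prop-1-en-1-yl]-2-oxooxolan-3-yl}phosphonate
Conditions: i-PrCOCl, pyridine, DMAP (cat.), CH2Cl2, 0 °C
Reagents that add atoms: isobutyryl chloride, CC(C)C(=O)Cl
Why: DMAP-assisted acylation of the only free hydroxyl (secondary, C8) installs the isobutyrate.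

Step 14
Reactants: 16 diethyl {(4R,5R)-4-[(1R,3R)-3-methyl-1-(2-methylpropanoyloxy)-3-(triethylsilyloxy)pent-4-en-1-yl]-5-[(Z)-2-methyl-3-(triethylsilyloxy)prop-1-en-1-yl]-2-oxooxolan-3-yl}phosphonate
Product: 17 diethyl {(4R,5R)-4-[(1R,3R)-3-methyl-1-(2-methylpropanoyloxy)-3-(triethylsilyloxy)pent-4-en-1-yl]-5-[(Z)-2-methyl-3-oxoprop-1-en-1-yl]-2-oxooxolan-3-yl}phosphonate
Conditions: (COCl)2, DMSO, CH2Cl2, −78 → −40 °C; then Et3N
Reagents that add atoms: none
Why: As in step 5, Swern conditions convert only the primary allylic silyl ether into the aldehyde (C3), at low temperature so that the (Z)-enal should not isomerise.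

Step 15
Reactants: 17 diethyl {(4R,5R)-4-[(1R,3R)-3-methyl-1-(2-methylpropanoyloxy)-3-(triethylsilyloxy)pent-4-en-1-yl]-5-[(Z)-2-methyl-3-oxoprop-1-en-1-yl]-2-oxooxolan-3-yl}phosphonate
Product: 18 diethyl {(4R,5R)-5-[(Z)-3-(hydroxyimino)-2-methylprop-1-en-1-yl]-4-[(1R,3R)-3-methyl-1-(2-methylpropanoyloxy)-3-(triethylsilyloxy)pent-4-en-1-yl]-2-oxooxolan-3-yl}phosphonate
Conditions: NH2OH·HCl, pyridine, EtOH, 0 °C
Reagents that add atoms: hydroxylamine hydrochloride, NO.Cl
Why: Condensation of the aldehyde with hydroxylamine under mild buffered conditions gives the aldoxime, whose C=N geometry is irrelevant.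

Step 16
Reactants: 18 diethyl {(4R,5R)-5-[(Z)-3-(hydroxyimino)-2-methylprop-1-en-1-yl]-4-[(1R,3R)-3-methyl-1-(2-methylpropanoyloxy)-3-(triethylsilyloxy)pent-4-en-1-yl]-2-oxooxolan-3-yl}phosphonate
Product: 21 (1R,6R,7R,8R,10R)-11-(diethoxyphosphoryl)-8-isobutyryloxy-10-(triethylsilyloxy)germacr-4Z-en-6,12-olide bridged C3=N–O–C1 (isoxazoline), via hydroximoyl chloride 19 (not isolated), via nitrile oxide 20 (not isolated)
Conditions: NCS, DMF, 0 °C → rt; then Et3N (syringe pump), CH2Cl2, 1 mM, 35 °C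
Reagents that add atoms: none
Why: NCS converts the aldoxime into hydroximoyl chloride 19, and slow dehydrochlorination by Et3N at high dilution releases the conjugated nitrile oxide 20, which adds in a concerted [3+2] fashion across the C1=C2 vinyl group; the closest known reaction type is the intramolecular nitrile oxide–olefin cycloaddition used in its bridged mode to make medium and large carbocyclic β-ketol equivalents. The isoxazoline ring closes by simultaneous C3–C2 and O–C1 bonding, and the ten-membered carbocycle closes through that same C3–C2 bond as the large ring of a 3,5-bridged (bicyclo[7.2.1]) isoxazoline, i.e. the bridged (endo) mode. The only new stereocentre, C1, is controlled by the adjacent quaternary C10 through the inside-alkoxy effect: the C10–OSiEt3 bond sits inside, the methyl anti and the ring tether (C9) outside, which should expose the alkene face leading to the (1R) isomer. The step needs O-to-C1 regiochemistry, which the monosubstituted alkene next to the quaternary C10 secures both electronically and sterically, and the alternative fused mode would also require a nine-membered ring. It needs chemoselectivity, which is secured because C11 is still an sp3 phosphonate carbon (no α-methylene lactone to act as a competing dipolarophile) and the only other alkene is the conjugated C4=C5 of the dipole itself. It needs ring closure to outrun furoxan dimerisation, which high dilution and the folding imposed by the (Z)-C4=C5 alkene and the trans-lactone ring should favour.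

Step 17
Reactants: 21 (1R,6R,7R,8R,10R)-11-(diethoxyphosphoryl)-8-isobutyryloxy-10-(triethylsilyloxy)germacr-4Z-en-6,12-olide bridged C3=N–O–C1
Product: 22 (1R,6R,7R,8R,10R)-8-isobutyryloxy-10-(triethylsilyloxy)germacra-4Z,11(13)-dien-6,12-olide bridged C3=N–O–C1
Conditions: K2CO3, aq. HCHO, THF, 0 °C → rt
Reagents that add atoms: formaldehyde, C=O
Why: Horner–Wadsworth–Emmons reaction of the α-phosphono lactone with formaldehyde under mild carbonate conditions installs the C11=C13 methylene only after the dipolar step.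

Step 18
Reactants: 22 (1R,6R,7R,8R,10R)-8-isobutyryloxy-10-(triethylsilyloxy)germacra-4Z,11(13)-dien-6,12-olide bridged C3=N–O–C1
Product: 24 (1R,6R,7R,8R,10R)-1-hydroxy-8-isobutyryloxy-3-oxo-10-(triethylsilyloxy)germacra-4Z,11(13)-dien-6,12-olide, via C3 N–H imine 23 (not isolated)
Conditions: Mo(CO)6, B(OH)3, MeCN/H2O, 80 °C
Reagents that add atoms: water, O
Why: Mo(CO)6-mediated reductive N–O cleavage of the isoxazoline gives β-hydroxy imine 23, which is hydrolysed in situ to the C3 ketone with C1 untouched; electron-poor alkenes are tolerated and B(OH)3 buffers the ammonia released.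

Step 19
Reactants: 24 (1R,6R,7R,8R,10R)-1-hydroxy-8-isobutyryloxy-3-oxo-10-(triethylsilyloxy)germacra-4Z,11(13)-dien-6,12-olide
Product: 25 (1R,6R,7R,8R,10R)-1,10-dihydroxy-8-isobutyryloxy-3-oxogermacra-4Z,11(13)-dien-6,12-olide
Conditions: HF·pyridine, pyridine, THF, 0 °C → rt
Reagents that add atoms: none
Why: Buffered fluoride cleavage of the tertiary silyl ether should leave the β-hydroxy enone, the isobutyrate and the α-methylene lactone intact.

**Compound list**

1 | 4-methylfuran-2(5H)-one | CC1=CC(=O)OC1 | starting material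
2 | (Z)-4-hydroxy-N-methoxy-N,3-dimethylbut-2-enamide | OC/C(C)=C\C(=O)N(C)OC | intermediate
3 | (Z)-N-methoxy-N,3-dimethyl-4-(triethylsilyloxy)but-2-enamide | CC[Si](CC)(CC)OC/C(C)=C\C(=O)N(C)OC | intermediate
4 | (S)-2-methylglycidol, (S)-(2-methyloxiran-2-yl)methanol | OC[C@@]1(C)CO1 | starting material
5 | (R)-2-methylpent-4-yne-1,2-diol | OC[C@](C)(O)CC#C | intermediate
6 | (R)-2-methyl-1,2-bis(triethylsilyloxy)pent-4-yne | CC[Si](CC)(CC)OC[C@](C)(O[Si](CC)(CC)CC)CC#C | intermediate
7 | (R)-2-methyl-2-(triethylsilyloxy)pent-4-ynal | O=C[C@](C)(O[Si](CC)(CC)CC)CC#C | intermediate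
8 | (R)-3-methyl-3-(triethylsilyloxy)hex-1-en-5-yne | C=C[C@](C)(O[Si](CC)(CC)CC)CC#C | intermediate
9 | lithium acetylide of 8 (formed in situ) | [Li]C#CC[C@@](C)(O[Si](CC)(CC)CC)C=C | intermediate
10 | (2Z,8R)-2,8-dimethyl-1,8-bis(triethylsilyloxy)deca-2,9-dien-5-yn-4-one | CC[Si](CC)(CC)OC/C(C)=C\C(=O)C#CC[C@@](C)(O[Si](CC)(CC)CC)C=C | intermediate
11 | (2Z,4R,8R)-2,8-dimethyl-1,8-bis(triethylsilyloxy)deca-2,9-dien-5-yn-4-ol | CC[Si](CC)(CC)OC/C(C)=C\[C@@H](O)C#CC[C@@](C)(O[Si](CC)(CC)CC)C=C | intermediate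
12 | (2Z,4S,5E,8R)-2,8-dimethyl-1,8-bis(triethylsilyloxy)deca-2,5,9-trien-4-ol | CC[Si](CC)(CC)OC/C(C)=C\[C@@H](O)/C=C/C[C@@](C)(O[Si](CC)(CC)CC)C=C | intermediate
13 | (1R,2Z)-3-methyl-1-{(2R,3R)-3-[(2R)-2-methyl-2-(triethylsilyloxy)but-3-en-1-yl]oxiran-2-yl}-4-(triethylsilyloxy)but-2-en-1-ol | CC[Si](CC)(CC)OC/C(C)=C\[C@@H](O)[C@H]1O[C@@H]1C[C@@](C)(O[Si](CC)(CC)CC)C=C | intermediate
14 | 2-(diethoxyphosphoryl)acetate ester of 13, (1R,2Z), oxirane (2S,3R), side chain (2R) | CC[Si](CC)(CC)OC/C(C)=C\[C@@H](OC(=O)CP(=O)(OCC)OCC)[C@H]1O[C@@H]1C[C@@](C)(O[Si](CC)(CC)CC)C=C | intermediate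
15 | diethyl {(4R,5R)-4-[(1R,3R)-1-hydroxy-3-methyl-3-(triethylsilyloxy)pent-4-en-1-yl]-5-[(Z)-2-methyl-3-(triethylsilyloxy)prop-1-en-1-yl]-2-oxooxolan-3-yl}phosphonate (C11 epimers) | CCOP(=O)(OCC)C1C(=O)O[C@H](/C=C(/C)CO[Si](CC)(CC)CC)[C@H]1[C@H](O)C[C@@](C)(O[Si](CC)(CC)CC)C=C | intermediate
16 | C8 isobutyrate of 15 | CCOP(=O)(OCC)C1C(=O)O[C@H](/C=C(/C)CO[Si](CC)(CC)CC)[C@H]1[C@H](OC(=O)C(C)C)C[C@@](C)(O[Si](CC)(CC)CC)C=C | intermediate
17 | (Z)-enal (C3 aldehyde) from 16 | CCOP(=O)(OCC)C1C(=O)O[C@H](/C=C(/C)C=O)[C@H]1[C@H](OC(=O)C(C)C)C[C@@](C)(O[Si](CC)(CC)CC)C=C | intermediate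
18 | aldoxime of 17 | CCOP(=O)(OCC)C1C(=O)O[C@H](/C=C(/C)C=NO)[C@H]1[C@H](OC(=O)C(C)C)C[C@@](C)(O[Si](CC)(CC)CC)C=C | intermediate
19 | hydroximoyl chloride from 18 (formed in situ) | CCOP(=O)(OCC)C1C(=O)O[C@H](/C=C(/C)C(Cl)=NO)[C@H]1[C@H](OC(=O)C(C)C)C[C@@](C)(O[Si](CC)(CC)CC)C=C | intermediate
20 | nitrile oxide from 19 (formed in situ) | CCOP(=O)(OCC)C1C(=O)O[C@H](/C=C(/C)C#[N+][O-])[C@H]1[C@H](OC(=O)C(C)C)C[C@@](C)(O[Si](CC)(CC)CC)C=C | intermediate
21 | (1R,6R,7R,8R,10R)-11-(diethoxyphosphoryl)-8-isobutyryloxy-10-(triethylsilyloxy)germacr-4Z-en-6,12-olide bridged C3=N–O–C1 (C11 epimers) | CCOP(=O)(OCC)C1C(=O)O[C@@H]2/C=C(/C)C3=NO[C@H](C3)[C@](C)(O[Si](CC)(CC)CC)C[C@@H](OC(=O)C(C)C)[C@@H]12 | intermediate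
22 | (1R,6R,7R,8R,10R)-8-isobutyryloxy-10-(triethylsilyloxy)germacra-4Z,11(13)-dien-6,12-olide bridged C3=N–O–C1 | C=C1C(=O)O[C@@H]2/C=C(/C)C3=NO[C@H](C3)[C@](C)(O[Si](CC)(CC)CC)C[C@@H](OC(=O)C(C)C)[C@@H]12 | intermediate
23 | C3 N–H imine of 24 (formed in situ) | C=C1C(=O)O[C@@H]2/C=C(/C)C(=N)C[C@@H](O)[C@](C)(O[Si](CC)(CC)CC)C[C@@H](OC(=O)C(C)C)[C@@H]12 | intermediate
24 | (1R,6R,7R,8R,10R)-1-hydroxy-8-isobutyryloxy-3-oxo-10-(triethylsilyloxy)germacra-4Z,11(13)-dien-6,12-olide | C=C1C(=O)O[C@@H]2/C=C(/C)C(=O)C[C@@H](O)[C@](C)(O[Si](CC)(CC)CC)C[C@@H](OC(=O)C(C)C)[C@@H]12 | intermediate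
25 | (1R,6R,7R,8R,10R)-1,10-dihydroxy-8-isobutyryloxy-3-oxogermacra-4Z,11(13)-dien-6,12-olide | C=C1C(=O)O[C@@H]2/C=C(/C)C(=O)C[C@@H](O)[C@](C)(O)C[C@@H](OC(=O)C(C)C)[C@@H]12 | target

**Step count and risks**

Total step count: 19. Longest linear sequence: 17 (steps 3–6, then 7–19).

Steps most likely to fail:

1. Step 16. The nitrile oxide may dimerise or oligomerise faster than the strained ten-membered ring closes, or the dipole may add to the wrong face of the vinyl group and give the C1 epimer. Fallback (sets out from 17, comes back at 24): close the same ring by olefin metathesis at C1=C2 and add the C1 oxygen afterwards. Addition of CH2=CHMgBr (THF, −78 °C, one extra equivalent for the acidic phosphonate C–H) to 17 would give the C3 vinyl carbinol F1. Ring-closing metathesis of its two terminal vinyl groups (second-generation Hoveyda–Grubbs catalyst, toluene, 80 °C, 1 mM) would give the ten-membered cyclic dienol F2. Dess–Martin oxidation would give the cross-conjugated dienone F3. Weitz–Scheffer epoxidation (t-BuOOH, DBU) of the less substituted C1=C2 enone from the exposed ring face would give the epoxy ketone F4. Reductive opening at C2 (PhSeSePh, NaBH4, AcOH, EtOH) would give the β-hydroxy ketone F5. Horner–Wadsworth–Emmons methylenation (K2CO3, aq. HCHO) would then return to 24.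

2. Step 18. The reductant or the ammonia released may attack the α-methylene lactone, the enone may be over-reduced, or the β-ketol may dehydrate at 80 °C. Fallback (sets out from 22, comes back at 24): mask the methylene lactone before the reduction. Conjugate addition of Me2NH (THF, 0 °C) to 22 would give the amine adduct F6. N–O cleavage with SmI2 and B(OH)3 (THF/H2O, 0 °C) and hydrolysis would give the hydroxy ketone amine F7. Quaternisation with MeI and elimination with NaHCO3 would regenerate the methylene lactone and return to 24.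

3. Step 8. Facial selectivity may erode because both ketone substituents are unsaturated and the catalyst may not tell them apart well. Fallback (sets out from 10, comes back at 13): set C6 by resolution in place of asymmetric reduction. Luche reduction (NaBH4, CeCl3·7H2O, MeOH, −78 °C) of 10 would give the C6-epimeric propargylic alcohols F8. NaAlH2(OCH2CH2OMe)2 would give the C6-epimeric (E)-dienols F9. Sharpless epoxidation with D-(−)-diisopropyl tartrate run as a kinetic resolution (Ti(OiPr)4, 0.6 equiv t-BuOOH, −20 °C) should epoxidise only the matched epimer to 13; the unreacted epimer is separated.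

**Further compounds**

F1 | step 16 | C3 vinyl carbinol from 17 (C3 epimers) | CCOP(=O)(OCC)C1C(=O)O[C@H](/C=C(/C)C(O)C=C)[C@H]1[C@H](OC(=O)C(C)C)C[C@@](C)(O[Si](CC)(CC)CC)C=C
F2 | step 16 | ten-membered germacra-1,4Z-dien-3-ol 6,12-olide with C11 phosphonate, 8-isobutyrate and 10-triethylsilyl ether | CCOP(=O)(OCC)C1C(=O)O[C@@H]2/C=C(/C)C(O)C=C[C@](C)(O[Si](CC)(CC)CC)C[C@@H](OC(=O)C(C)C)[C@@H]12
F3 | step 16 | cross-conjugated germacra-1,4Z-dien-3-one from F2 | CCOP(=O)(OCC)C1C(=O)O[C@@H]2/C=C(/C)C(=O)C=C[C@](C)(O[Si](CC)(CC)CC)C[C@@H](OC(=O)C(C)C)[C@@H]12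
F4 | step 16 | 1,2-epoxy-3-ketone from F3 | CCOP(=O)(OCC)C1C(=O)O[C@@H]2/C=C(/C)C(=O)C3O[C@H]3[C@](C)(O[Si](CC)(CC)CC)C[C@@H](OC(=O)C(C)C)[C@@H]12
F5 | step 16 | (1R)-1-hydroxy-3-ketone with C11 phosphonate | CCOP(=O)(OCC)C1C(=O)O[C@@H]2/C=C(/C)C(=O)C[C@@H](O)[C@](C)(O[Si](CC)(CC)CC)C[C@@H](OC(=O)C(C)C)[C@@H]12
F6 | step 18 | 13-(dimethylamino) adduct of 22 | CN(C)CC1C(=O)O[C@@H]2/C=C(/C)C3=NO[C@H](C3)[C@](C)(O[Si](CC)(CC)CC)C[C@@H](OC(=O)C(C)C)[C@@H]12
F7 | step 18 | 13-(dimethylamino) adduct of 24 | CN(C)CC1C(=O)O[C@@H]2/C=C(/C)C(=O)C[C@@H](O)[C@](C)(O[Si](CC)(CC)CC)C[C@@H](OC(=O)C(C)C)[C@@H]12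
F8 | step 8 | C6-epimeric mixture of propargylic alcohol 11 | CC[Si](CC)(CC)OC/C(C)=C\C(O)C#CC[C@@](C)(O[Si](CC)(CC)CC)C=C
F9 | step 8 | C6-epimeric mixture of dienol 12 | CC[Si](CC)(CC)OC/C(C)=C\C(O)/C=C/C[C@@](C)(O[Si](CC)(CC)CC)C=C
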